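The readings stem from a simulated flask for an exercise; the scatter is artificial.

1. The easy step is to read the substrate column. Both earlier runs, at different loadings, hold nearly the same fraction of the charge at 80.0 s: 65.0 % in birch, 69.1 % in elm. Their mean is 67.0 %, and eta and beta are reckoned onward from it.

common to all: gas phase 53 mM (held)
- birch: substrate 0.067 M; run made earlier
- elm: substrate 0.15 M; run made earlier
- eta: substrate 0.10 M; time 2.0 min
- beta: substrate 0.10 M; time 4.0 min

| run | time / s | over-reacted product / % | target / % | substrate / % | side product / % |
|---|---|---|---|---|---|
| birch | 10.0 | 0 | 2.1 | 98.8 | 0.1 |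
| birch | 15.0 | 0 | 1.9 | 96.6 | 1.2 |
| birch | 25.0 | 0.4 | 5.9 | 93.2 | 0 |
| birch | 40.0 | 3.1 | 9.1 | 86.9 | 2.0 |
| birch | 60.0 | 6.1 | 13.9 | 77.3 | 2.2 |
| birch | 80.0 | 12.4 | 16.7 | 65.0 | 3.4 |
| elm | 12.0 | 0.2 | 2.3 | 100.0 | 1.3 |
| elm | 25.0 | 0 | 6.0 | 93.7 | 0 |
| elm | 40.0 | 2.1 | 7.6 | 86.6 | 0.6 |
| elm | 50.0 | 1.3 | 11.0 | 83.0 | 3.7 |
| elm | 60.0 | 4.0 | 12.1 | 80.7 | 5.5 |
| elm | 80.0 | 9.8 | 13.8 | 69.1 | 8.0 |

(standard deviation of a reading: 1 percentage point)

- percent here means substrate units held: one side product counts as two
- at the start none of the gas is dissolved
- the numbers in the tables scatter with a standard deviation of 1 percentage point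
- steps under discussion: gas phase <-> dissolved gas; substrate + dissolved gas -> target; dissolved gas + target -> over-reacted product; substrate + target -> side product

- which of these there is most of at the end, counted by the substrate in it, eta (target / side product / substrate / over-reacted product)
- which of these there is most of at the end, counted by the substrate in it, beta (target / side product / substrate / over-reacted product)
- the largest of these amounts at the end, in percent of the substrate charged, eta
- the largest of these amounts at the end, in percent of the substrate charged, beta

2. Upper edge: the mean fade rate since the start, 0.300 min⁻¹, slow start included. Carried on from 80.0 s, it leaves 54.9 % at 2.0 min in eta and 30.1 % at 4.0 min in beta.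

3. Lower edge: the late fade rate 0.386 min⁻¹, the percent rate of substrate loss between 40.0 s and 80.0 s, a pseudo-first-order constant read from the two runs. It is larger than the mean rate. It leaves 51.8 % in eta and 23.9 % in beta. This edge holds while the fade rate rises no further.

4. My reckoning: eta keeps more than half of its charge as substrate, so substrate leads there. Beta's substrate has fallen below a third. In birch's last interval, over-reacted product gained 6.3 percentage points, faster than target's 2.8 points, so over-reacted product is my call for beta.

5. The forecast says substrate at 54 % for eta, inside the bracket, and over-reacted product at 52 % for beta, with beta's substrate at 22 %, just under the lower edge. Its ground: “The substrate fades at nearly the same percent rate at 0.067 and 0.15 M, so the loss is first order in substrate.”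

6. The flask gives substrate at 53.6 % in eta, and over-reacted product at 50.4 % in beta, where substrate stands at 23.9 %.

    gas phase ⇌ dissolved gas, rate k1*(csat - [dissolved gas]) (kL = 0.0340 s⁻¹)
    substrate + dissolved gas → target (k = 0.160 L mol⁻¹ s⁻¹)
    dissolved gas + target → over-reacted product (k = 0.480 L mol⁻¹ s⁻¹)
    substrate + target → side product (k = 0.0490 L mol⁻¹ s⁻¹)

7. Substrate still leads eta in part because of the drag of gas crossing into solution, acting together with the time allowed. Without that drag, eta's substrate stands at 33.3 % instead of 53.6 %. At 20.0 min it stands at 0.00893 %.

8. For eta read at 8.0 min, the late fade rate leaves 5.11 %. The computed flask holds 3.82 % substrate, and over-reacted product leads at 77.2 %.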